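**Plan**
1. The oxolane oxygen O1 lies between two benzylic carbons, C2 and C5, each para to a phenolic OH, and a mirror plane runs through O1 and the midpoint of C3–C4. Both C–O bonds are therefore water adducts of one meso bis(p-quinone methide).
2. Retrosynthesis: cut C2–O1 and C5–O1 (O1 = water) and join C2 to C5 as a temporary cyclobutane bond. Then cut that bond and C3–C4 by retro-[2+2] to two ferulic acid units. The 3-OMe groups are helpers that keep each ring a monophenol.
3. Forward: ferulic acid is acetylated and two units are hung head-to-head on naphthalene-1,8-diol. Light closes the cyclobutane, LiAlH4 frees the template and the diol, and acetylation followed by selective phenol release gives the bis-phenol diacetate. Oxidative C–C cleavage in water closes the oxolane (last ring), and IBX/dithionite exchanges OMe for OH.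
4. Stereochemistry: the syn head-to-head [2+2] of two E-alkenes sets C3/C4 cis and aryl/CH2 trans. C3 and C4 survive the C–C cleavage and relay C2 and C5 (each trans to its neighbour) by substrate control.

Key step: step 7

Remark on the chemistry: with two identical halves, the descriptors 2R,3S,4R,5S describe a meso compound (C2/C3 trans, C3/C4 cis, C4/C5 trans). The given structure has no enantiomer, so only relative configuration has to be controlled.

Step 1
Reactants: 1 (E)-ferulic acid
Product: 2 (E)-4-O-acetylferulic acid
Conditions: Ac2O, pyridine, rt; aqueous work-up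
Reagents that add atoms: acetic anhydride CC(=O)OC(C)=O
Why: Standard pyridine-promoted O-acetylation masks the phenol so that only the carboxyl group is activated in step 2, the aqueous work-up hydrolyses any mixed anhydride, and no stereocentre is formed.

Step 2
Reactants: 2 (E)-4-O-acetylferulic acid (2 equiv); 3 naphthalene-1,8-diol
Product: 4 naphthalene-1,8-diyl bis[(E)-3-(4-acetoxy-3-methoxyphenyl)prop-2-enoate]
Conditions: DCC (2.2 equiv), DMAP (cat.), CH2Cl2, 0 °C → rt
Reagents that add atoms: none
Why: Steglich esterification of both peri-hydroxyls holds the two E-cinnamoyl arms parallel, head-to-head and within bonding distance, and no stereocentre is formed.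

Step 3
Reactants: 4 naphthalene-1,8-diyl bis[(E)-3-(4-acetoxy-3-methoxyphenyl)prop-2-enoate]
Product: 5 naphthalene-1,8-diyl (1R,2S,3R,4S)-3,4-bis(4-acetoxy-3-methoxyphenyl)cyclobutane-1,2-dicarboxylate (cyclic diester; meso; β-truxinate pattern)
Conditions: hν (365 nm LED or medium-pressure Hg lamp through Pyrex), ground crystalline powder between glass plates, rt
Reagents that add atoms: none
Why: In this template-directed topochemical [2+2] photocycloaddition the two stacked E-alkenes add suprafacially in the syn head-to-head sense, which should set all four cyclobutane stereocentres at once as the meso isomer (ester/ester cis, aryl/aryl cis, ester/aryl trans).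

Step 4
Reactants: 5 template-bound β-truxinate
Product: 6 [(1R,2S,3R,4S)-3,4-bis(4-hydroxy-3-methoxyphenyl)cyclobutane-1,2-diyl]dimethanol (meso)
Conditions: LiAlH4 (excess), THF, 0 °C → rt; aq. Rochelle salt, then 1 M HCl to pH 4
Reagents that add atoms: none
Why: Hydride reduction of all four aryl esters frees the template, both phenols and the diol in one operation, and the fast reduction of the activated aryl esters should outrun enolisation so that the cis-1,2 relation is kept.

Step 5
Reactants: 6 cyclobutane tetraol
Product: 7 tetraacetate of 6 (meso)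
Conditions: Ac2O, pyridine, DMAP (cat.), rt
Reagents that add atoms: acetic anhydride CC(=O)OC(C)=O
Why: Exhaustive acetylation installs the two primary acetates of the target without any selectivity demand and touches no stereocentre.

Step 6
Reactants: 7 cyclobutane tetraacetate
Product: 8 [(1R,2S,3R,4S)-3,4-bis(4-hydroxy-3-methoxyphenyl)cyclobutane-1,2-diyl]bis(methylene) diacetate (meso)
Conditions: pyrrolidine (2.5 equiv), CH2Cl2, 0 °C → rt, short contact time
Reagents that add atoms: none
Why: In this chemoselective aminolysis the aryl acetates (phenoxide leaving group) should react with pyrrolidine far faster than the primary alkyl acetates, so only the two phenols are released.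

Step 7
Reactants: 8 cyclobutane bis-phenol diacetate
Product: 11 [(2R,3S,4R,5S)-2,5-bis(4-hydroxy-3-methoxyphenyl)oxolane-3,4-diyl]bis(methylene) diacetate (meso), via meso bis(p-quinone methide) 9 (not isolated), via hydroxy quinone methide 10 (not isolated)
Conditions: FeCl3·6H2O (2.1 equiv), acetone–H2O (4:1), 0 °C → rt, Ar
Reagents that add atoms: water O
Why: Fe(III) oxidises one guaiacyl OH to the phenoxyl radical, whose spin at the para carbon drives β-scission of the strained, doubly benzylic C3–C4 bond of the cyclobutane, and a second one-electron oxidation with loss of H+ turns the resulting p-hydroxybenzyl radical into the second quinone methide, so that meso bis(p-quinone methide) 9, the species expected from 8–8′ radical coupling of a γ-acetylated monolignol, arises with its two sp3 stereocentres untouched. Water adds 1,6 to either (enantiotopic) quinone methide to give 10, and the new benzylic OH then closes the oxolane by 5-exo-trig oxa-1,6-addition to the remaining quinone methide. The closest known reaction types are the oxidative ring opening of 1,2-bis(4-hydroxyaryl)cyclobutanes to bis-quinone methides that are captured by O-nucleophiles, and the water-mediated tetrahydrofuran formation in 8–8′ coupling of γ-acylated monolignols. C3 and C4 keep the cis relation set in step 3 and relay C2 and C5: in the envelope transition state each aryl group takes the pseudo-equatorial site anti to the neighbouring CH2OAc, and because p-hydroxybenzyl ether bonds ionise reversibly in the HCl/Fe(III) medium, any 2,3-cis or 4,5-cis epimer should drain to the trans,cis,trans isomer, the only one without a cis aryl/CH2OAc pair. The step needs O- over C-capture and 7,7′- over 7,9′-closure: the two acetates remove the side-chain OH groups that would otherwise close a 7,9′-epoxide, water in large excess should outrun Friedel–Crafts attack by the re-aromatised ring, and the methyl ethers keep each ring a monophenol so that oxidation ends at the p-quinone methide level. The oxidant is held near two equivalents because only 8 has the strain-release exit that makes its oxidation irreversible, which should spare the phenols of 11.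

Step 8
Reactants: 11 bis-guaiacyl oxolane diacetate
Product: 13 [(2R,3S,4R,5S)-2,5-bis(3,4-dihydroxyphenyl)oxolane-3,4-diyl]bis(methylene) diacetate (meso; target), via bis(o-quinone) 12 (not isolated)
Conditions: IBX (2.4 equiv), THF, rt, dark; then Na2S2O4, H2O, rt
Reagents that add atoms: IBX (2-iodoxybenzoic acid) O=C1OI(=O)(O)c2ccccc12
Why: In this IBX oxidative demethylation of 2-methoxyphenols, a reaction type known for guaiacyl lignans, oxygen is delivered to the OMe-bearing ortho carbon and methanol is expelled to give the o-quinone, which dithionite reduces in the same flask to the catechol under near-neutral conditions that leave the acetates and the four stereocentres alone.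

**Compound list**
1 | (E)-ferulic acid | COc1cc(/C=C/C(O)=O)ccc1O | starting material
2 | (E)-4-O-acetylferulic acid | COc1cc(/C=C/C(O)=O)ccc1OC(C)=O | intermediate
3 | naphthalene-1,8-diol | Oc1cccc2cccc(O)c12 | starting material
4 | naphthalene-1,8-diyl bis[(E)-3-(4-acetoxy-3-methoxyphenyl)prop-2-enoate] | CC(=O)Oc1ccc(/C=C/C(=O)Oc2cccc3cccc(OC(=O)/C=C/c4ccc(OC(C)=O)c(OC)c4)c23)cc1OC | intermediate
5 | template-bound β-truxinate (meso; ester/ester cis, aryl/aryl cis, ester/aryl trans) | CC(=O)Oc1ccc(cc1OC)[C@H]1[C@@H](c2ccc(OC(C)=O)c(OC)c2)[C@@H]2C(=O)Oc3cccc4cccc(OC(=O)[C@H]12)c34 | intermediate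
6 | [(1R,2S,3R,4S)-3,4-bis(4-hydroxy-3-methoxyphenyl)cyclobutane-1,2-diyl]dimethanol (meso) | OC[C@@H]1[C@H](CO)[C@@H](c2ccc(O)c(OC)c2)[C@H]1c1ccc(O)c(OC)c1 | intermediate
7 | tetraacetate of 6 (meso) | CC(=O)OC[C@@H]1[C@H](COC(C)=O)[C@@H](c2ccc(OC(C)=O)c(OC)c2)[C@H]1c1ccc(OC(C)=O)c(OC)c1 | intermediate
8 | [(1R,2S,3R,4S)-3,4-bis(4-hydroxy-3-methoxyphenyl)cyclobutane-1,2-diyl]bis(methylene) diacetate (meso) | CC(=O)OC[C@@H]1[C@H](COC(C)=O)[C@@H](c2ccc(O)c(OC)c2)[C@H]1c1ccc(O)c(OC)c1 | intermediate
9 | meso bis(p-quinone methide), 2,3-bis(acetoxymethyl)butane-1,4-diylidene core | CC(=O)OC[C@@H](C=C1C=CC(=O)C(OC)=C1)[C@H](COC(C)=O)C=C1C=CC(=O)C(OC)=C1 | intermediate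
10 | hydroxy quinone methide (mono-hydrate of 9; racemic, one enantiomer drawn) | CC(=O)OC[C@@H]([C@@H](O)c1ccc(O)c(OC)c1)[C@H](COC(C)=O)C=C1C=CC(=O)C(OC)=C1 | intermediate
11 | [(2R,3S,4R,5S)-2,5-bis(4-hydroxy-3-methoxyphenyl)oxolane-3,4-diyl]bis(methylene) diacetate (meso) | CC(=O)OC[C@@H]1[C@H](COC(C)=O)[C@@H](c2ccc(O)c(OC)c2)O[C@H]1c1ccc(O)c(OC)c1 | intermediate
12 | bis(o-quinone) of the target | CC(=O)OC[C@@H]1[C@H](COC(C)=O)[C@@H](C2=CC(=O)C(=O)C=C2)O[C@H]1C1=CC(=O)C(=O)C=C1 | intermediate
13 | [(2R,3S,4R,5S)-2,5-bis(3,4-dihydroxyphenyl)oxolane-3,4-diyl]bis(methylene) diacetate (CNP0416169.1) | CC(=O)OC[C@@H]1[C@H](COC(C)=O)[C@@H](c2ccc(O)c(O)c2)O[C@H]1c1ccc(O)c(O)c1 | target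

**Total steps:** 8. **Longest linear sequence:** 8 (1 → 13).

**Steps most likely to fail**

Step 7. Several things may go wrong:
- facial control in the two C–O bond formations may be incomplete;
- the re-aromatised ring may capture the second quinone methide by Friedel–Crafts attack;
- a quinone methide may tautomerise to a styrene;
- the product phenols may be oxidised further while starting material remains.

The fallback sets out from 8 and separates C–C cleavage from ring closure. Ag2O in MeOH–CH2Cl2 opens the cyclobutane, and methanol in large excess traps both quinone methides by intermolecular 1,6-addition. This should give the acyclic 1,4-dimethoxy-1,4-diaryl-2,3-bis(acetoxymethyl)butane F1 as a mixture of benzylic epimers. After removal of the oxidant, catalytic p-TsOH in wet acetonitrile exchanges the benzylic methoxy groups through p-hydroxybenzyl cations. Hydration and cyclo-etherification then proceed under purely thermodynamic control, and the route is rejoined at 11.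

Step 3. The crystals of 4 may be photostable, or they may lose order at partial conversion so that only E/Z isomerisation continues. The fallback sets out from 1 and replaces the covalent template by a non-covalent host. The 2:1 inclusion complex of ferulic acid in cucurbit[8]uril (or γ-cyclodextrin) in water is irradiated. This type of host is known to steer cinnamic acids to the syn head-to-head dimer, here 4,4′-dihydroxy-3,3′-dimethoxy-β-truxinic acid F2. BH3·THF then reduces both carboxyl groups without base, so no epimerisation is expected, and the route is rejoined at 6.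

Step 8. The o-quinone stage may tautomerise at the benzylic ether carbon, IBX may oxidise the benzylic positions, or hydroxylation at the free ortho position may compete with demethylation. The fallback changes the protecting-group strategy so that the last step is a hydrogenolysis. It sets out from 3 and from commercial 3-benzyloxy-4-hydroxybenzaldehyde F3.
- Knoevenagel–Doebner condensation with malonic acid (pyridine, piperidine) gives (E)-3-benzyloxy-4-hydroxycinnamic acid F4.
- Ac2O/pyridine gives its 4-O-acetate F5.
- Steglich esterification with 3 gives the template diester F6.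
- Solid-state irradiation gives the template-bound benzyl-series β-truxinate F7.
- LiAlH4 gives the benzyl-series tetraol F8.
- Ac2O/pyridine gives the benzyl-series tetraacetate F9.
- Pyrrolidine gives the benzyl-series bis-phenol diacetate F10.
- FeCl3·6H2O in aqueous acetone gives the 3-O-benzyl oxolane diacetate F11.
- H2 (1 atm), Pd/C, EtOAc, rt removes both benzyl ethers, a mild debenzylation with precedent on 2,5-diaryloxolanes, and the route is rejoined at 13.

**Further compounds**
F1 | step 7 | 1,4-dimethoxy-1,4-bis(4-hydroxy-3-methoxyphenyl)-2,3-bis(acetoxymethyl)butane (2,3-meso core; benzylic epimers) | CC(=O)OC[C@@H](C(OC)c1ccc(O)c(OC)c1)[C@H](COC(C)=O)C(OC)c1ccc(O)c(OC)c1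
F2 | step 3 | 4,4′-dihydroxy-3,3′-dimethoxy-β-truxinic acid (meso) | OC(=O)[C@@H]1[C@H](C(O)=O)[C@@H](c2ccc(O)c(OC)c2)[C@H]1c1ccc(O)c(OC)c1
F3 | step 8 | 3-benzyloxy-4-hydroxybenzaldehyde (commercial) | O=Cc1ccc(O)c(OCc2ccccc2)c1
F4 | step 8 | (E)-3-benzyloxy-4-hydroxycinnamic acid | OC(=O)/C=C/c1ccc(O)c(OCc2ccccc2)c1
F5 | step 8 | (E)-4-acetoxy-3-benzyloxycinnamic acid | CC(=O)Oc1ccc(/C=C/C(O)=O)cc1OCc1ccccc1
F6 | step 8 | naphthalene-1,8-diyl bis[(E)-3-(4-acetoxy-3-benzyloxyphenyl)prop-2-enoate] | CC(=O)Oc1ccc(/C=C/C(=O)Oc2cccc3cccc(OC(=O)/C=C/c4ccc(OC(C)=O)c(OCc5ccccc5)c4)c23)cc1OCc1ccccc1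
F7 | step 8 | template-bound benzyl-series β-truxinate (meso) | CC(=O)Oc1ccc(cc1OCc1ccccc1)[C@H]1[C@@H](c2ccc(OC(C)=O)c(OCc3ccccc3)c2)[C@@H]2C(=O)Oc3cccc4cccc(OC(=O)[C@H]12)c34
F8 | step 8 | benzyl-series tetraol (meso) | OC[C@@H]1[C@H](CO)[C@@H](c2ccc(O)c(OCc3ccccc3)c2)[C@H]1c1ccc(O)c(OCc2ccccc2)c1
F9 | step 8 | benzyl-series tetraacetate (meso) | CC(=O)OC[C@@H]1[C@H](COC(C)=O)[C@@H](c2ccc(OC(C)=O)c(OCc3ccccc3)c2)[C@H]1c1ccc(OC(C)=O)c(OCc2ccccc2)c1
F10 | step 8 | benzyl-series bis-phenol diacetate (meso) | CC(=O)OC[C@@H]1[C@H](COC(C)=O)[C@@H](c2ccc(O)c(OCc3ccccc3)c2)[C@H]1c1ccc(O)c(OCc2ccccc2)c1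
F11 | step 8 | 3-O-benzyl oxolane diacetate (meso) | CC(=O)OC[C@@H]1[C@H](COC(C)=O)[C@@H](c2ccc(O)c(OCc3ccccc3)c2)O[C@H]1c1ccc(O)c(OCc2ccccc2)c1
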